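**Strategy**

The ten-membered ring (C1–C10) is read as a Carroll retron: the oxygen on C2, the C3–C4 ethano link and the exocyclic C5=C16 methylene are exactly what an allyl β-keto ester leaves after decarboxylative allyl transfer. The precursor is therefore a twelve-membered β-keto lactone in which C3 is tied through a sacrificial carboxyl carbon to O–C16 of a 2-methylenepropane-1,3-diyl unit on C5. Zerovalent palladium ionises this ester and the tethered enolate closes the carbocycle by forming C3–C4, creating the C2 ketone and the exo-methylene and expelling CO2 in one operation. The lactone and C6–C14 stereocentres are set before; chloride, epoxide and acetates follow.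

Key step: step 33

Remark on numbering: briarane numbering is used for all intermediates (C1–C10 ten-membered ring; C1, C10–C14 six-membered ring; C15 methyl on C1; C16 methylene on C5; C17, C18, C19 lactone CH, methyl and carbonyl; C20 epoxide CH2); α/β refer to the six-membered ring, β being the face of C15.

Assumption: in step 22 the (–)-Ipc2BOTf antipode is taken as the one that selects the required enolate face; if the sense is the opposite, the (+)-reagent is used.

**Route**

Step 1
Reactants: 1 2-methylcyclohexane-1,3-dione; 2 allyl bromide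
Product: 3 2-methyl-2-(prop-2-en-1-yl)cyclohexane-1,3-dione
Conditions: NaOH (1 M aq), Bu4NI (cat.), rt
Reagents that add atoms: none
Why: C-alkylation of the stabilised 1,3-dione anion (enolate alkylation) gives the achiral, prochiral dione that carries C1 with its methyl group.

Step 2
Reactants: 3 2-methyl-2-(prop-2-en-1-yl)cyclohexane-1,3-dione
Product: 4 (2S,3S)-3-hydroxy-2-methyl-2-(prop-2-en-1-yl)cyclohexan-1-one
Conditions: baker's yeast, sucrose, H2O, 30 °C
Reagents that add atoms: none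
Why: Enzymatic desymmetrising ketone reduction of a 2,2-disubstituted 1,3-dione sets C1 and C14 together, the hydroxyl ending cis to the allyl group.

Step 3
Reactants: 4 (2S,3S)-3-hydroxy-2-methyl-2-(prop-2-en-1-yl)cyclohexan-1-one
Product: 5 (2S,3S)-3-hydroxy-2-methyl-2-[(E)-prop-1-en-1-yl]cyclohexan-1-one
Conditions: PdCl2(MeCN)2 (5 mol %), toluene, 80 °C
Reagents that add atoms: none
Why: Metal-hydride alkene isomerisation moves the terminal double bond to the more stable internal position and turns the allyl group into a masked formyl group (C2).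

Step 4
Reactants: 5 (2S,3S)-3-hydroxy-2-methyl-2-[(E)-prop-1-en-1-yl]cyclohexan-1-one
Product: 7 (2S,3S)-3-hydroxy-2-(hydroxymethyl)-2-methylcyclohexan-1-one, via keto aldehyde 6 (not isolated)
Conditions: O3, CH2Cl2/MeOH, –78 °C; Me2S; then NaBH4, EtOH, –78 °C
Reagents that add atoms: ozone, [O-][O+]=O
Why: Ozonolysis followed by chemoselective borohydride reduction of the aldehyde beside the hindered ketone gives the C2 carbinol without touching C1 or C14.

Step 5
Reactants: 7 (2S,3S)-3-hydroxy-2-(hydroxymethyl)-2-methylcyclohexan-1-one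
Product: 8 acetonide ketone (isopropylidene acetal across O2 and O14, cis-fused 1,3-dioxane; C10 ketone)
Conditions: 2,2-dimethoxypropane, PPTS, CH2Cl2, rt
Reagents that add atoms: 2,2-dimethoxypropane, COC(C)(C)OC
Why: Acid-catalysed transketalisation ties the cis 1,3-diol into one acetal that survives all basic and organometallic steps.

Step 6
Reactants: 8 acetonide ketone
Product: 9 acetonide enone (C10 ketone, C11=C12)
Conditions: IBX, DMSO/fluorobenzene, 70 °C
Reagents that add atoms: none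
Why: IBX dehydrogenation of a ketone can only give the C11=C12 enone because C1 is quaternary.

Step 7
Reactants: 9 acetonide enone
Product: 10 C11-(hydroxymethyl) enone (C20–OH)
Conditions: CH2O (37 % aq), DMAP (0.3 equiv), THF/H2O, rt
Reagents that add atoms: formaldehyde, C=O
Why: Morita–Baylis–Hillman hydroxymethylation installs C20 on C11, the catalyst adding to the unhindered β-carbon C12.

Step 8
Reactants: 10 C11-(hydroxymethyl) enone
Product: 11 11β,12β-epoxy ketone
Conditions: H2O2 (30 %), NaOH (cat.), MeOH, 0 °C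
Reagents that add atoms: hydrogen peroxide, OO
Why: Weitz–Scheffer nucleophilic epoxidation is expected on the convex face anti to the dioxane, and this C12 configuration is erased in step 13.

Step 9
Reactants: 11 11β,12β-epoxy ketone
Product: 12 allylic diol (12β-OH, C20–OH, C10=C11)
Conditions: N2H4·H2O, AcOH (cat.), MeOH, 0 °C to rt
Reagents that add atoms: none
Why: Wharton transposition (epoxy hydrazone, loss of N2) moves the oxygen to C12 and the double bond to C10=C11, giving the cyclohexenylmethanol needed for the Claisen step.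

Step 10
Reactants: 13 methyl glycolate
Product: 14 methyl 2-(methoxymethoxy)acetate
Conditions: MOMCl, i-Pr2NEt, CH2Cl2, 0 °C to rt
Reagents that add atoms: chloromethyl methyl ether, COCCl
Why: O-alkylation with an α-chloro ether gives a chelating acetal-protected glycolate.

Step 11
Reactants: 14 methyl 2-(methoxymethoxy)acetate
Product: 15 2-(methoxymethoxy)acetic acid
Conditions: LiOH, THF/H2O, 0 °C; then 1 M HCl to pH 3
Reagents that add atoms: lithium hydroxide, [Li+].[OH-]
Why: Ester saponification leaves the acetal intact under cold, briefly acidic work-up.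

Step 12
Reactants: 12 allylic diol; 15 2-(methoxymethoxy)acetic acid
Product: 16 C20 (methoxymethoxy)acetate, 12β-OH free
Conditions: EDC·HCl, DMAP (0.1 equiv), CH2Cl2, –20 °C
Reagents that add atoms: none
Why: Carbodiimide (Steglich) esterification acylates the primary allylic alcohol much faster than the ring secondary one.

Step 13
Reactants: 16 C20 (methoxymethoxy)acetate
Product: 17 C12 enone (C12=O, C10=C11)
Conditions: Dess–Martin periodinane, NaHCO3, CH2Cl2, 0 °C
Reagents that add atoms: none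
Why: Dess–Martin oxidation gives the transposed enone, so C12 can be reset by reduction.

Step 14
Reactants: 17 C12 enone
Product: 18 12α-alcohol (12R)
Conditions: NaBH4, CeCl3·7H2O, MeOH, –78 °C
Reagents that add atoms: none
Why: Luche 1,2-reduction delivers hydride to give the alcohol cis to O14, as in reductions of 5-substituted cyclohex-2-enones, and spares the ester.

Step 15
Reactants: 18 12α-alcohol
Product: 19 12α-OMOM glycolate ester
Conditions: MOMCl, i-Pr2NEt, Bu4NI (cat.), CH2Cl2, 0 °C to rt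
Reagents that add atoms: chloromethyl methyl ether, COCCl
Why: Acetal protection of the allylic alcohol under non-nucleophilic base leaves the ester untouched.

Step 16
Reactants: 19 12α-OMOM glycolate ester
Product: 21 (9S)-9-OMOM C8 carboxylic acid (10α-H, C11=C20 methylene), via silyl ketene acetal 20 (not isolated)
Conditions: LiHMDS, THF, –78 °C; TMSCl/Et3N; –78 to 23 °C; dilute HCl work-up
Reagents that add atoms: none
Why: Ireland–Claisen rearrangement through the chelated (Z)-ketene acetal and a chair transition state gives the 9,10-syn pair, bond formation at C10 taking the β face away from the axial C2 methylene and the α-oxygens, and the allyl shift creates the C11=C20 methylene.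

Step 17
Reactants: 21 C8 carboxylic acid
Product: 22 Weinreb amide of 21
Conditions: MeNHOMe·HCl, EDC·HCl, HOBt, i-Pr2NEt, CH2Cl2, 0 °C to rt
Reagents that add atoms: N,O-dimethylhydroxylamine hydrochloride, CNOC.Cl
Why: Carbodiimide amidation via the HOBt ester does not epimerise the α-alkoxy centre C9.

Step 18
Reactants: 23 tributyl(iodomethyl)stannane; 24 4-methoxybenzyl alcohol
Product: 25 tributyl{[(4-methoxybenzyl)oxy]methyl}stannane
Conditions: NaH, THF/DMF, 0 °C to rt
Reagents that add atoms: none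
Why: Williamson etherification of the alkoxide with the primary iodide gives the hydroxymethyl-anion precursor.

Step 19
Reactants: 22 Weinreb amide; 25 tributyl{[(4-methoxybenzyl)oxy]methyl}stannane
Product: 27 C8 ketone with C7H2–OPMB, via alkoxymethyllithium 26 (not isolated)
Conditions: 25, n-BuLi, THF, –78 °C; then 22, –78 °C; NH4Cl
Reagents that add atoms: none
Why: Tin–lithium exchange followed by Weinreb ketone synthesis stops at the ketone through the chelated tetrahedral intermediate and leaves C9 untouched.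

Step 20
Reactants: 28 2-methylenepropane-1,3-diol
Product: 29 2-{[(tert-butyldiphenylsilyl)oxy]methyl}prop-2-en-1-ol
Conditions: NaH (1 equiv), TBDPSCl, THF, 0 °C
Reagents that add atoms: tert-butyl(chloro)diphenylsilane, CC(C)(C)[Si](Cl)(c1ccccc1)c1ccccc1
Why: Monosilylation of a symmetric diol through its monosodium alkoxide.

Step 21
Reactants: 29 2-{[(tert-butyldiphenylsilyl)oxy]methyl}prop-2-en-1-ol
Product: 30 2-{[(tert-butyldiphenylsilyl)oxy]methyl}prop-2-enal
Conditions: Dess–Martin periodinane, NaHCO3, CH2Cl2, 0 °C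
Reagents that add atoms: none
Why: Dess–Martin oxidation of the allylic alcohol gives the enal that carries C4, C5, C6 and C16.

Step 22
Reactants: 27 C8 ketone with C7H2–OPMB; 30 2-{[(tert-butyldiphenylsilyl)oxy]methyl}prop-2-enal
Product: 32 syn-aldol (6R-OH, 7S-OPMB), via boron enolate 31 (not isolated)
Conditions: (–)-Ipc2BOTf, i-Pr2NEt, CH2Cl2, –78 °C; 30, –78 to –20 °C; H2O2, pH 7 buffer/MeOH
Reagents that add atoms: none
Why: Boron aldol reaction in which the (Z)-enol borinate formed at the less hindered C7 gives the 6,7-syn adduct through a Zimmerman–Traxler chair and the Ipc ligands choose the enolate face (reagent control over the C9 centre).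

Step 23
Reactants: 32 syn-aldol
Product: 33 6-O-TBS ether
Conditions: TBSOTf, 2,6-lutidine, CH2Cl2, –78 °C
Reagents that add atoms: tert-butyldimethylsilyl triflate, CC(C)(C)[Si](C)(C)OS(=O)(=O)C(F)(F)F
Why: Silylation at low temperature protects the allylic C6 oxygen without retro-aldol cleavage.

Step 24
Reactants: 33 6-O-TBS ether
Product: 34 7-hydroxy ketone
Conditions: DDQ, CH2Cl2/pH 7 buffer, 0 °C
Reagents that add atoms: none
Why: Oxidative cleavage of the PMB ether is selective over the MOM, silyl and acetonide groups.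

Step 25
Reactants: 34 7-hydroxy ketone
Product: 35 7-O-acrylate
Conditions: acryloyl chloride, i-Pr2NEt, CH2Cl2, –78 to 0 °C
Reagents that add atoms: acryloyl chloride, C=CC(=O)Cl
Why: Acylation of the only free hydroxyl sets up the lactone carbons C17, C18 and C19.

Step 26
Reactants: 35 7-O-acrylate
Product: 36 lactone (8R-OH, 17R-methyl γ-lactone)
Conditions: Cu(OAc)2·H2O (5 mol %), rac-BINAP (5 mol %), (Me2HSi)2O, THF, 0 °C to rt; then 1 M HCl, 0 °C
Reagents that add atoms: none
Why: Copper hydride reductive aldol cyclisation (conjugate reduction, then intramolecular aldol of the (Z)-enolate on the C8 ketone) puts the C9 chain trans to C6 on the new five-membered ring and the C18 methyl cis to the C8 hydroxyl.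

Step 27
Reactants: 36 lactone
Product: 37 2,14-diol
Conditions: PPTS, MeOH, 40 °C
Reagents that add atoms: none
Why: Mild acid transketalisation removes the acetonide while MOM ethers, the secondary TBS ether and the TBDPS ether stay.

Step 28
Reactants: 37 2,14-diol
Product: 38 C2 aldehyde with 14-OH
Conditions: TEMPO (0.2 equiv), PhI(OAc)2, CH2Cl2, rt
Reagents that add atoms: none
Why: Oxoammonium oxidation is selective for the primary C2 alcohol over the secondary C14 and tertiary C8 alcohols.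

Step 29
Reactants: 38 C2 aldehyde with 14-OH
Product: 39 C2 aldehyde 14-acetate
Conditions: Ac2O, pyridine, DMAP (cat.), CH2Cl2, 0 °C to rt
Reagents that add atoms: acetic anhydride, CC(=O)OC(C)=O
Why: Acetylation installs the final C14 ester and blocks this hydroxyl against the acylketene of step 32, while the hindered tertiary C8 hydroxyl does not react.

Step 30
Reactants: 39 C2 aldehyde 14-acetate
Product: 40 tert-butyl β-keto ester (C2 ketone, C3H2, CO2t-Bu)
Conditions: tert-butyl diazoacetate, SnCl2 (0.2 equiv), CH2Cl2, rt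
Reagents that add atoms: tert-butyl diazoacetate, CC(C)(C)OC(=O)C=[N+]=[N-]
Why: Roskamp homologation (diazo ester addition, 1,2-hydride shift, loss of N2) converts the non-enolisable aldehyde directly into the β-keto ester that carries C3.

Step 31
Reactants: 40 tert-butyl β-keto ester
Product: 41 16-hydroxy β-keto ester
Conditions: TBAF, AcOH (1:1), THF, 0 °C to rt
Reagents that add atoms: none
Why: Buffered fluoride removes the primary allylic TBDPS group faster than the hindered secondary TBS ether at C6.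

Step 32
Reactants: 41 16-hydroxy β-keto ester
Product: 43 twelve-membered β-keto lactone, via acylketene 42 (not isolated)
Conditions: toluene, 110 °C, slow addition, 0.5 mM
Reagents that add atoms: none
Why: Thermal loss of tert-butanol gives an acylketene that is trapped intramolecularly by the only unhindered hydroxyl (acylketene macrolactonisation), with no stereocentre involved.

Step 33
Reactants: 43 twelve-membered β-keto lactone
Product: 45 ten-membered C2 ketone (briarane skeleton, C5=C16 methylene), via ring-closed keto acid 44 (not isolated)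
Conditions: Pd(PPh3)4 (10 mol %), THF, 40 °C, 1 mM
Reagents that add atoms: none
Why: Zerovalent palladium ionises the only allylic ester (C16–O) of 43 to a zwitterion in which a 2-substituted π-allyl unit (C4–C5–C16) and a β-keto carboxylate are held together by the C1–C10–C9–C8–C7–C6 chain, carbon C3 attacks a CH2 terminus of the allyl unit and the resulting β-keto acid 44 loses CO2. The closest known reactions are the palladium-catalysed decarboxylative allylation of allyl β-keto esters (palladium Carroll rearrangement) and Tsuji–Trost macrocyclisation. The ten-membered carbocycle is closed by intramolecular attack on an allyl terminus, the ring taking in the central carbon C5 and leaving the other terminus as the exocyclic C16 methylene, a net 12-to-10 ring contraction. No lasting stereocentre is created (C3 of 44 is lost on decarboxylation), so no stereocontrol is required. The step needs C-allylation within the ion pair instead of oligomerisation, O-allylation or protonation, which high dilution and the tether should secure, and it needs no regiocontrol, because both allyl termini are CH2 and give the same product, the π-allyl unit has no β-hydrogen to eliminate, and C3 is the only enolisable carbon next to C2 since C1 is quaternary. The C6 silyl ether, the C12 MOM ether, the non-allylic acetate and the lactone are not ionised.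

Step 34
Reactants: 45 ten-membered C2 ketone
Product: 46 (2R)-alcohol
Conditions: (S)-2-methyl-CBS-oxazaborolidine (0.5 equiv), catecholborane, toluene, –78 to –40 °C
Reagents that add atoms: none
Why: Corey–Bakshi–Shibata reduction distinguishes the quaternary C1 side from the C3 methylene side and should give the 2R alcohol under reagent control, catecholborane sparing the alkenes, acetate and lactone.

Step 35
Reactants: 46 (2R)-alcohol
Product: 47 2,9,12-triol (8-OH also free)
Conditions: Me2BBr, CH2Cl2, –78 °C; then sat. NaHCO3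
Reagents that add atoms: none
Why: Bromoborane acetal cleavage removes both MOM groups at low temperature without touching the TBS ether, the acetate or the lactone.

Step 36
Reactants: 47 2,9,12-triol
Product: 48 11α,20-epoxide
Conditions: VO(acac)2 (5 mol %), t-BuOOH, CH2Cl2, 0 °C
Reagents that add atoms: tert-butyl hydroperoxide, CC(C)(C)OO
Why: Hydroxyl-directed vanadium-catalysed epoxidation delivers oxygen to the C11=C20 methylene syn to the allylic 12α-hydroxyl, while the C5=C16 alkene has no free allylic hydroxyl.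

Step 37
Reactants: 48 11α,20-epoxide
Product: 49 2,9,12,14-tetraacetate 6-O-TBS ether
Conditions: Ac2O, DMAP, pyridine, CH2Cl2, rt
Reagents that add atoms: acetic anhydride, CC(=O)OC(C)=O
Why: DMAP-catalysed acetylation esterifies the three secondary alcohols and leaves the hindered tertiary C8 hydroxyl free.

Step 38
Reactants: 49 tetraacetate 6-O-TBS ether
Product: 50 (6R)-allylic alcohol
Conditions: HF·pyridine, pyridine, THF, 0 °C to rt
Reagents that add atoms: none
Why: Pyridine-buffered fluoride desilylation is compatible with the acetates and the epoxide.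

Step 39
Reactants: 50 (6R)-allylic alcohol
Product: 51 CNP0349227.1 (target, 6S chloride)
Conditions: PPh3, hexachloroacetone, 2,6-di-tert-butylpyridine, CH2Cl2, –40 to 0 °C
Reagents that add atoms: hexachloroacetone, O=C(C(Cl)(Cl)Cl)C(Cl)(Cl)Cl
Why: Appel-type chlorination through the oxyphosphonium salt displaces the secondary allylic alcohol by SN2 with inversion (6R to 6S), a reagent pair chosen for its low tendency to allylic transposition.

**Compound list**

1 | 2-methylcyclohexane-1,3-dione | CC1C(=O)CCCC1=O | starting material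
2 | allyl bromide | C=CCBr | starting material
3 | 2-methyl-2-(prop-2-en-1-yl)cyclohexane-1,3-dione | C=CCC1(C)C(=O)CCCC1=O | intermediate
4 | (2S,3S)-3-hydroxy-2-methyl-2-(prop-2-en-1-yl)cyclohexan-1-one | C=CC[C@@]1(C)[C@@H](O)CCCC1=O | intermediate
5 | (2S,3S)-3-hydroxy-2-methyl-2-[(E)-prop-1-en-1-yl]cyclohexan-1-one | C/C=C/[C@@]1(C)[C@@H](O)CCCC1=O | intermediate
6 | (1R,2S)-2-hydroxy-1-methyl-6-oxocyclohexane-1-carbaldehyde | O=C[C@@]1(C)[C@@H](O)CCCC1=O | intermediate
7 | (2S,3S)-3-hydroxy-2-(hydroxymethyl)-2-methylcyclohexan-1-one | OC[C@@]1(C)[C@@H](O)CCCC1=O | intermediate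
8 | acetonide ketone (O2/O14 isopropylidene acetal of 7) | CC1(C)OC[C@@]2(C)[C@@H](O1)CCCC2=O | intermediate
9 | acetonide enone (C11=C12) | CC1(C)OC[C@@]2(C)[C@@H](O1)CC=CC2=O | intermediate
10 | C11-(hydroxymethyl) enone | CC1(C)OC[C@@]2(C)[C@@H](O1)CC=C(CO)C2=O | intermediate
11 | 11β,12β-epoxy ketone | CC1(C)OC[C@@]2(C)[C@@H](O1)C[C@@H]3O[C@]3(CO)C2=O | intermediate
12 | allylic diol (12β-OH, C20–OH, C10=C11) | CC1(C)OC[C@@]2(C)[C@@H](O1)C[C@H](O)C(CO)=C2 | intermediate
13 | methyl glycolate | COC(=O)CO | starting material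
14 | methyl 2-(methoxymethoxy)acetate | COCOCC(=O)OC | intermediate
15 | 2-(methoxymethoxy)acetic acid | COCOCC(=O)O | intermediate
16 | C20 (methoxymethoxy)acetate, 12β-OH | CC1(C)OC[C@@]2(C)[C@@H](O1)C[C@H](O)C(COC(=O)COCOC)=C2 | intermediate
17 | C12 enone | CC1(C)OC[C@@]2(C)[C@@H](O1)CC(=O)C(COC(=O)COCOC)=C2 | intermediate
18 | 12α-alcohol (12R) | CC1(C)OC[C@@]2(C)[C@@H](O1)C[C@@H](O)C(COC(=O)COCOC)=C2 | intermediate
19 | 12α-OMOM glycolate ester | CC1(C)OC[C@@]2(C)[C@@H](O1)C[C@@H](OCOC)C(COC(=O)COCOC)=C2 | intermediate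
20 | (Z)-O-trimethylsilyl ketene acetal of 19 | CC1(C)OC[C@@]2(C)[C@@H](O1)C[C@@H](OCOC)C(CO/C(O[Si](C)(C)C)=C/OCOC)=C2 | intermediate
21 | (9S)-9-OMOM C8 carboxylic acid (10α-H, C11=C20) | CC1(C)OC[C@@]2(C)[C@@H](O1)C[C@@H](OCOC)C(=C)[C@@H]2[C@H](OCOC)C(=O)O | intermediate
22 | Weinreb amide of 21 | CC1(C)OC[C@@]2(C)[C@@H](O1)C[C@@H](OCOC)C(=C)[C@@H]2[C@H](OCOC)C(=O)N(C)OC | intermediate
23 | tributyl(iodomethyl)stannane | CCCC[Sn](CCCC)(CCCC)CI | starting material
24 | 4-methoxybenzyl alcohol | COc1ccc(CO)cc1 | starting material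
25 | tributyl{[(4-methoxybenzyl)oxy]methyl}stannane | CCCC[Sn](CCCC)(CCCC)COCc1ccc(OC)cc1 | intermediate
26 | {[(4-methoxybenzyl)oxy]methyl}lithium | [Li]COCc1ccc(OC)cc1 | intermediate
27 | C8 ketone with C7H2–OPMB | CC1(C)OC[C@@]2(C)[C@@H](O1)C[C@@H](OCOC)C(=C)[C@@H]2[C@H](OCOC)C(=O)COCc1ccc(OC)cc1 | intermediate
28 | 2-methylenepropane-1,3-diol | C=C(CO)CO | starting material
29 | 2-{[(tert-butyldiphenylsilyl)oxy]methyl}prop-2-en-1-ol | C=C(CO)CO[Si](c1ccccc1)(c1ccccc1)C(C)(C)C | intermediate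
30 | 2-{[(tert-butyldiphenylsilyl)oxy]methyl}prop-2-enal | C=C(C=O)CO[Si](c1ccccc1)(c1ccccc1)C(C)(C)C | intermediate
31 | (Z)-diisopinocampheylboron enolate of 27 (Ipc groups from the (–)-reagent, drawn without their stereocentres) | CC1(C)OC[C@@]2(C)[C@@H](O1)C[C@@H](OCOC)C(=C)[C@@H]2[C@H](OCOC)/C(OB(C1CC2CC(C1C)C2(C)C)C1CC2CC(C1C)C2(C)C)=C/OCc1ccc(OC)cc1 | intermediate
32 | syn-aldol (6R-OH, 7S-OPMB) | CC1(C)OC[C@@]2(C)[C@@H](O1)C[C@@H](OCOC)C(=C)[C@@H]2[C@H](OCOC)C(=O)[C@@H](OCc1ccc(OC)cc1)[C@H](O)C(=C)CO[Si](c1ccccc1)(c1ccccc1)C(C)(C)C | intermediate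
33 | 6-O-TBS ether of 32 | CC1(C)OC[C@@]2(C)[C@@H](O1)C[C@@H](OCOC)C(=C)[C@@H]2[C@H](OCOC)C(=O)[C@@H](OCc1ccc(OC)cc1)[C@H](O[Si](C)(C)C(C)(C)C)C(=C)CO[Si](c1ccccc1)(c1ccccc1)C(C)(C)C | intermediate
34 | 7-hydroxy ketone | CC1(C)OC[C@@]2(C)[C@@H](O1)C[C@@H](OCOC)C(=C)[C@@H]2[C@H](OCOC)C(=O)[C@@H](O)[C@H](O[Si](C)(C)C(C)(C)C)C(=C)CO[Si](c1ccccc1)(c1ccccc1)C(C)(C)C | intermediate
35 | 7-O-acrylate | CC1(C)OC[C@@]2(C)[C@@H](O1)C[C@@H](OCOC)C(=C)[C@@H]2[C@H](OCOC)C(=O)[C@@H](OC(=O)C=C)[C@H](O[Si](C)(C)C(C)(C)C)C(=C)CO[Si](c1ccccc1)(c1ccccc1)C(C)(C)C | intermediate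
36 | lactone (8R-OH, 17R) | CC1(C)OC[C@@]2(C)[C@@H](O1)C[C@@H](OCOC)C(=C)[C@@H]2[C@H](OCOC)[C@]1(O)[C@@H](C)C(=O)O[C@H]1[C@H](O[Si](C)(C)C(C)(C)C)C(=C)CO[Si](c1ccccc1)(c1ccccc1)C(C)(C)C | intermediate
37 | 2,14-diol | OC[C@@]1(C)[C@@H](O)C[C@@H](OCOC)C(=C)[C@@H]1[C@H](OCOC)[C@]1(O)[C@@H](C)C(=O)O[C@H]1[C@H](O[Si](C)(C)C(C)(C)C)C(=C)CO[Si](c1ccccc1)(c1ccccc1)C(C)(C)C | intermediate
38 | C2 aldehyde with 14-OH | O=C[C@@]1(C)[C@@H](O)C[C@@H](OCOC)C(=C)[C@@H]1[C@H](OCOC)[C@]1(O)[C@@H](C)C(=O)O[C@H]1[C@H](O[Si](C)(C)C(C)(C)C)C(=C)CO[Si](c1ccccc1)(c1ccccc1)C(C)(C)C | intermediate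
39 | C2 aldehyde 14-acetate | O=C[C@@]1(C)[C@@H](OC(C)=O)C[C@@H](OCOC)C(=C)[C@@H]1[C@H](OCOC)[C@]1(O)[C@@H](C)C(=O)O[C@H]1[C@H](O[Si](C)(C)C(C)(C)C)C(=C)CO[Si](c1ccccc1)(c1ccccc1)C(C)(C)C | intermediate
40 | tert-butyl β-keto ester | CC(C)(C)OC(=O)CC(=O)[C@@]1(C)[C@@H](OC(C)=O)C[C@@H](OCOC)C(=C)[C@@H]1[C@H](OCOC)[C@]1(O)[C@@H](C)C(=O)O[C@H]1[C@H](O[Si](C)(C)C(C)(C)C)C(=C)CO[Si](c1ccccc1)(c1ccccc1)C(C)(C)C | intermediate
41 | 16-hydroxy β-keto ester | CC(C)(C)OC(=O)CC(=O)[C@@]1(C)[C@@H](OC(C)=O)C[C@@H](OCOC)C(=C)[C@@H]1[C@H](OCOC)[C@]1(O)[C@@H](C)C(=O)O[C@H]1[C@H](O[Si](C)(C)C(C)(C)C)C(=C)CO | intermediate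
42 | acylketene | O=C=CC(=O)[C@@]1(C)[C@@H](OC(C)=O)C[C@@H](OCOC)C(=C)[C@@H]1[C@H](OCOC)[C@]1(O)[C@@H](C)C(=O)O[C@H]1[C@H](O[Si](C)(C)C(C)(C)C)C(=C)CO | intermediate
43 | twelve-membered β-keto lactone | O=C1CC(=O)[C@@]2(C)[C@@H](OC(C)=O)C[C@@H](OCOC)C(=C)[C@@H]2[C@H](OCOC)[C@]3(O)[C@@H](C)C(=O)O[C@H]3[C@H](O[Si](C)(C)C(C)(C)C)C(=C)CO1 | intermediate
44 | ring-closed C3 carboxylic acid (C3 unassigned) | C=C1CC(C(=O)O)C(=O)[C@@]2(C)[C@@H](OC(C)=O)C[C@@H](OCOC)C(=C)[C@@H]2[C@H](OCOC)[C@]2(O)[C@@H](C)C(=O)O[C@H]2[C@@H]1O[Si](C)(C)C(C)(C)C | intermediate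
45 | ten-membered C2 ketone | C=C1CCC(=O)[C@@]2(C)[C@@H](OC(C)=O)C[C@@H](OCOC)C(=C)[C@@H]2[C@H](OCOC)[C@]2(O)[C@@H](C)C(=O)O[C@H]2[C@@H]1O[Si](C)(C)C(C)(C)C | intermediate
46 | (2R)-alcohol | C=C1CC[C@@H](O)[C@@]2(C)[C@@H](OC(C)=O)C[C@@H](OCOC)C(=C)[C@@H]2[C@H](OCOC)[C@]2(O)[C@@H](C)C(=O)O[C@H]2[C@@H]1O[Si](C)(C)C(C)(C)C | intermediate
47 | 2,9,12-triol | C=C1CC[C@@H](O)[C@@]2(C)[C@@H](OC(C)=O)C[C@@H](O)C(=C)[C@@H]2[C@H](O)[C@]2(O)[C@@H](C)C(=O)O[C@H]2[C@@H]1O[Si](C)(C)C(C)(C)C | intermediate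
48 | 11α,20-epoxide | C=C1CC[C@@H](O)[C@@]2(C)[C@@H](OC(C)=O)C[C@@H](O)[C@]3(CO3)[C@@H]2[C@H](O)[C@]2(O)[C@@H](C)C(=O)O[C@H]2[C@@H]1O[Si](C)(C)C(C)(C)C | intermediate
49 | 2,9,12,14-tetraacetate 6-O-TBS ether | C=C1CC[C@@H](OC(C)=O)[C@@]2(C)[C@@H](OC(C)=O)C[C@@H](OC(C)=O)[C@]3(CO3)[C@@H]2[C@H](OC(C)=O)[C@]2(O)[C@@H](C)C(=O)O[C@H]2[C@@H]1O[Si](C)(C)C(C)(C)C | intermediate
50 | (6R)-allylic alcohol | C=C1CC[C@@H](OC(C)=O)[C@@]2(C)[C@@H](OC(C)=O)C[C@@H](OC(C)=O)[C@]3(CO3)[C@@H]2[C@H](OC(C)=O)[C@]2(O)[C@@H](C)C(=O)O[C@H]2[C@@H]1O | intermediate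
51 | CNP0349227.1 | C=C1CC[C@@H](OC(C)=O)[C@@]2(C)[C@@H](OC(C)=O)C[C@@H](OC(C)=O)[C@]3(CO3)[C@@H]2[C@H](OC(C)=O)[C@]2(O)[C@@H](C)C(=O)O[C@H]2[C@H]1Cl | target

**Count and risks**

Total step count: 39. Longest linear sequence: 34 steps (1–9, 12–17, 19, 22–39).

Most likely to fail:

1. Step 33. The ion pair may collapse between molecules (oligomerisation), or the enolate may be protonated or O-allylated before the ring closes. The fallback sets out from 41 and returns at 45. CBr4/PPh3 converts 41 into the C16 allylic bromide F1. Cs2CO3 in MeCN at high dilution then closes the ten-membered ring by C-alkylation of the β-keto ester at C3, giving the ring-closed tert-butyl β-keto ester F2. Heating F2 in wet DMSO at 120 °C releases tert-butanol and CO2 (acylketene hydrolysis, decarboxylation) and gives 45.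

2. Step 22. Facial selectivity of the enolate may be poor if the C9 centre and the boron ligands are mismatched, giving the 6,7-bis-epimeric syn adduct. The fallback sets out from 22 and returns at 33.
   - DIBAL-H reduces 22 to the C8 aldehyde F3.
   - An Evans syn aldol (Bu2BOTf, Et3N) with (R)-4-benzyl-3-{[(4-methoxybenzyl)oxy]acetyl}oxazolidin-2-one sets C7 under auxiliary control and gives the imide F4.
   - TESOTf gives the C8 silyl ether F5, and LiBH4 removes the auxiliary to give the primary alcohol F6.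
   - Dess–Martin oxidation gives the C6 aldehyde F7.
   - Chelation-controlled (MgBr2) addition of the Grignard reagent from 2-bromo-3-[(tert-butyldiphenylsilyl)oxy]prop-1-ene gives the 6,7-syn allylic alcohol F8.
   - TBSOTf gives the bis-silyl ether F9, buffered HF·pyridine removes the triethylsilyl group to give the C8 alcohol F10, and Dess–Martin oxidation of F10 gives 33.

3. Step 39. The oxyphosphonium salt may collapse by SN2′ (allylic transposition to the primary chloride), or elimination or epoxide opening may occur. The fallback sets out from 50 and returns at 51: MsCl/Et3N at –30 °C gives the isolated mesylate F11, which is displaced in a separate SN2 step by LiCl in DMF at 0 °C.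

Further compounds
F1 | step 33 | C16 allylic bromide of the β-keto ester | CC(C)(C)OC(=O)CC(=O)[C@@]1(C)[C@@H](OC(C)=O)C[C@@H](OCOC)C(=C)[C@@H]1[C@H](OCOC)[C@]1(O)[C@@H](C)C(=O)O[C@H]1[C@H](O[Si](C)(C)C(C)(C)C)C(=C)CBr
F2 | step 33 | ring-closed tert-butyl β-keto ester (C3 unassigned) | C=C1CC(C(=O)OC(C)(C)C)C(=O)[C@@]2(C)[C@@H](OC(C)=O)C[C@@H](OCOC)C(=C)[C@@H]2[C@H](OCOC)[C@]2(O)[C@@H](C)C(=O)O[C@H]2[C@@H]1O[Si](C)(C)C(C)(C)C
F3 | step 22 | C8 aldehyde | CC1(C)OC[C@@]2(C)[C@@H](O1)C[C@@H](OCOC)C(=C)[C@@H]2[C@H](OCOC)C=O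
F4 | step 22 | Evans syn-aldol imide (C8–OH, C7–OPMB) | CC1(C)OC[C@@]2(C)[C@@H](O1)C[C@@H](OCOC)C(=C)[C@@H]2[C@H](OCOC)[C@H](O)[C@@H](OCc1ccc(OC)cc1)C(=O)N1[C@H](Cc2ccccc2)COC1=O
F5 | step 22 | C8 triethylsilyl ether of F4 | CC1(C)OC[C@@]2(C)[C@@H](O1)C[C@@H](OCOC)C(=C)[C@@H]2[C@H](OCOC)[C@H](O[Si](CC)(CC)CC)[C@@H](OCc1ccc(OC)cc1)C(=O)N1[C@H](Cc2ccccc2)COC1=O
F6 | step 22 | C6 primary alcohol | CC1(C)OC[C@@]2(C)[C@@H](O1)C[C@@H](OCOC)C(=C)[C@@H]2[C@H](OCOC)[C@H](O[Si](CC)(CC)CC)[C@@H](OCc1ccc(OC)cc1)CO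
F7 | step 22 | C6 aldehyde | CC1(C)OC[C@@]2(C)[C@@H](O1)C[C@@H](OCOC)C(=C)[C@@H]2[C@H](OCOC)[C@H](O[Si](CC)(CC)CC)[C@@H](OCc1ccc(OC)cc1)C=O
F8 | step 22 | 6,7-syn allylic alcohol | CC1(C)OC[C@@]2(C)[C@@H](O1)C[C@@H](OCOC)C(=C)[C@@H]2[C@H](OCOC)[C@H](O[Si](CC)(CC)CC)[C@@H](OCc1ccc(OC)cc1)[C@H](O)C(=C)CO[Si](c1ccccc1)(c1ccccc1)C(C)(C)C
F9 | step 22 | 6-O-TBS 8-O-TES ether | CC1(C)OC[C@@]2(C)[C@@H](O1)C[C@@H](OCOC)C(=C)[C@@H]2[C@H](OCOC)[C@H](O[Si](CC)(CC)CC)[C@@H](OCc1ccc(OC)cc1)[C@H](O[Si](C)(C)C(C)(C)C)C(=C)CO[Si](c1ccccc1)(c1ccccc1)C(C)(C)C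
F10 | step 22 | C8 alcohol | CC1(C)OC[C@@]2(C)[C@@H](O1)C[C@@H](OCOC)C(=C)[C@@H]2[C@H](OCOC)[C@H](O)[C@@H](OCc1ccc(OC)cc1)[C@H](O[Si](C)(C)C(C)(C)C)C(=C)CO[Si](c1ccccc1)(c1ccccc1)C(C)(C)C
F11 | step 39 | (6R)-mesylate of 50 | C=C1CC[C@@H](OC(C)=O)[C@@]2(C)[C@@H](OC(C)=O)C[C@@H](OC(C)=O)[C@]3(CO3)[C@@H]2[C@H](OC(C)=O)[C@]2(O)[C@@H](C)C(=O)O[C@H]2[C@@H]1OS(C)(=O)=O
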